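**Assumptions (one line):** terpenoid carbons are numbered as in the natural product (C1 = ArCH2 … C15 = CMe2Br); the target SMILES corresponds to 6S,7S,10R,11S,14S; compounds 1, 2, 8, both CBS antipodes and the L‑fructose‑derived (ent) Shi ketone are taken as commercial. This is an unprecedented, designed route, not a reproduction of a published synthesis.

## Retrosynthetic overview

1. Bromophycolide A ⇒ phenol pivalate; the C10‑Br/C11‑OH bromohydrin comes from a (10S,11S)‑epoxide opened by bromide at C10 with inversion; C15‑Br comes from the tertiary carbinol next to the lactone ester.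
2. The 15‑membered macrolactone (second ring) is closed by lactonization of the benzoic acid onto the secondary C14‑OH.
3. C14 is set by CBS reduction of a ketone; the C12–C13 bond comes from alkylating a methyl‑ketone enolate with a C12 allylic bromide.
4. The bromocyclohexene (first ring; C6, C7) comes from an enantioselective bromonium‑ene cyclization of a 12‑bromofarnesyl arene; the allylic bromide deactivates Δ10.
5. The farnesyl arene comes from allyl 4‑hydroxybenzoate and farnesyl bromide; the C12 handle comes from SeO2 oxidation.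

## Route

**Step 1**
Reactants: 1 allyl 4‑hydroxybenzoate; 2 (2E,6E)‑farnesyl bromide
Product: 3 allyl 4‑hydroxy‑3‑[(2E,6E)‑3,7,11‑trimethyldodeca‑2,6,10‑trienyl]benzoate
Conditions: NaH, toluene, 0 → 23 °C, then 2
Reagents that add atoms: none (farnesyl unit comes from 2)
Why: C‑alkylation of a sodium phenoxide in a non‑polar solvent occurs ortho (para is blocked) by SN2 at the primary allylic bromide, keeping the E‑olefins; the O‑alkylated by‑product is separated.

**Step 2**
Reactants: 3
Product: 4 allyl 3‑[(2E,6E)‑farnesyl]‑4‑(pivaloyloxy)benzoate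
Conditions: PivCl, Et3N, DMAP (cat.), CH2Cl2, 0 °C
Reagents that add atoms: pivaloyl chloride, CC(C)(C)C(Cl)=O
Why: Acylation gives an aryl ester that makes the phenol oxygen non‑nucleophilic and the ring resistant to Br+, preventing chroman formation and ring bromination later.

**Step 3**
Reactants: 4
Product: 5 allyl 3‑[(2E,6E,10E)‑12‑hydroxy‑3,7,11‑trimethyldodeca‑2,6,10‑trienyl]‑4‑(pivaloyloxy)benzoate
Conditions: SeO2 (cat.), t‑BuOOH, salicylic acid (cat.), CH2Cl2, 0 → 23 °C (partial conversion, recycle 4)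
Reagents that add atoms: tert‑butyl hydroperoxide, CC(C)(C)OO (oxygen source; SeO2, O=[Se]=O, is the catalyst)
Why: Sharpless–Umbreit SeO2 allylic oxidation (ene/[2,3]) selectively hydroxylates the E‑methyl of the terminal gem‑dimethyl olefin of polyprenyl chains.

**Step 4**
Reactants: 5
Product: 6 allyl 3‑[(2E,6E,10E)‑12‑bromo‑3,7,11‑trimethyldodeca‑2,6,10‑trienyl]‑4‑(pivaloyloxy)benzoate
Conditions: CBr4, PPh3, CH2Cl2, 0 °C
Reagents that add atoms: carbon tetrabromide, BrC(Br)(Br)Br
Why: Appel bromination of a primary allylic alcohol proceeds by SN2 without allylic transposition.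

**Step 5**
Reactants: 6
Product: 7 allyl 3‑{[(5S,6S)‑5‑bromo‑6‑[(3E)‑5‑bromo‑4‑methylpent‑3‑enyl]‑2,6‑dimethylcyclohex‑1‑enyl]methyl}‑4‑(pivaloyloxy)benzoate (C6 S, C7 S)
Conditions: chiral BINOL‑derived thiophosphoramide Lewis base (10 mol %; antipode chosen experimentally to give 6S,7S), DBDMH, toluene/CH2Cl2, −90 °C; then MsOH (cat.), CH2Cl2, 0 °C
Reagents that add atoms: 1,3‑dibromo‑5,5‑dimethylhydantoin, CC1(C)N(Br)C(=O)N(Br)C1=O
Why: Lewis‑base‑catalysed enantioselective bromonium‑ene (polyene) cyclization adds Br (C6) and C2 (C7) anti across the E‑Δ6 olefin through a chair transition state, with the catalyst setting the absolute sense; Δ10 is deactivated by its allylic bromide, and acid equilibrates the olefin isomers to the tetrasubstituted (β‑cyclogeranyl‑type) Δ2 position.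

**Step 6**
Reactants: 7; 8 3‑methyl‑3‑(trimethylsilyloxy)butan‑2‑one
Product: 9 allyl 3‑{[(5S,6S)‑5‑bromo‑6‑[(3E)‑4,8‑dimethyl‑7‑oxo‑8‑(trimethylsilyloxy)non‑3‑enyl]‑2,6‑dimethylcyclohex‑1‑enyl]methyl}‑4‑(pivaloyloxy)benzoate
Conditions: 8, LDA, THF, −78 °C; then 7, DMPU, −78 → −40 °C
Reagents that add atoms: none (C13–C15 unit comes from 8)
Why: Alkylation of the only possible (methyl‑side) lithium enolate by SN2 at the primary allylic bromide forms C12–C13; the neopentyl secondary C6‑Br, the hindered pivalate and the benzoate are slow to react at low temperature.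

**Step 7**
Reactants: 9
Product: 10 allyl 3‑{[(5S,6S)‑5‑bromo‑6‑[(3E,7S)‑7,8‑dihydroxy‑4,8‑dimethylnon‑3‑enyl]‑2,6‑dimethylcyclohex‑1‑enyl]methyl}‑4‑(pivaloyloxy)benzoate (C14 S)
Conditions: (R)‑Me‑CBS (20 mol %), catecholborane, toluene, −78 °C; then citric acid, MeOH (removes TMS)
Reagents that add atoms: none (hydride only)
Why: Corey–Bakshi–Shibata reduction distinguishes the bulky C(Me)2OTMS group from the CH2 chain, and the (R)‑catalyst gives the 14S carbinol by reagent control, while catecholborane leaves the alkenes and esters untouched.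

**Step 8**
Reactants: 10
Product: 11 3‑{[(5S,6S)‑5‑bromo‑6‑[(3E,7S)‑7,8‑dihydroxy‑4,8‑dimethylnon‑3‑enyl]‑2,6‑dimethylcyclohex‑1‑enyl]methyl}‑4‑(pivaloyloxy)benzoic acid
Conditions: Pd(PPh3)4 (5 mol %), PhSiH3, CH2Cl2, 23 °C
Reagents that add atoms: none
Why: Tsuji–Trost deallylation frees the acid under neutral conditions, so the aryl pivalate and alkyl bromide survive, which saponification would not allow.

**Step 9**
Reactants: 11
Product: 12 (6S,7S,10E,14S)‑macrolactone: 15‑membered lactone at C14‑O, free C15‑OH, Δ10 E‑olefin, phenol pivalate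
Conditions: MNBA, DMAP, Et3N, toluene (1 mM, syringe pump), 23 → 60 °C
Reagents that add atoms: none
Why: Shiina macrolactonization acylates only the secondary C14‑OH (the tertiary C15‑OH is inert), closing the 15‑membered ring with retention at C14.

**Step 10**
Reactants: 12
Product: 13 (6S,7S,10E,14S)‑6,15‑dibromo macrolactone pivalate
Conditions: 1‑bromo‑N,N,2‑trimethylpropenylamine, CH2Cl2, 0 → 23 °C
Reagents that add atoms: 1‑bromo‑N,N,2‑trimethylprop‑1‑en‑1‑amine, CC(C)=C(Br)N(C)C
Why: Ghosez‑type α‑haloenamine deoxybromination under neutral conditions, with ionization assisted by the neighbouring C14 benzoate (dioxolanylium ion) and bromide collapsing at the tertiary C15, so the C14–O bond is never broken.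

**Step 11**
Reactants: 13
Product: 14 (6S,7S,10S,11S,14S)‑10,11‑epoxide of 13
Conditions: ent‑Shi ketone (L‑fructose‑derived, 30 mol %), Oxone, K2CO3, Bu4NHSO4, MeCN/DMM/aq. buffer (pH 10.5), 0 °C
Reagents that add atoms: Oxone (potassium peroxymonosulfate), [K+].[O-]S(=O)(=O)OO
Why: Shi asymmetric epoxidation (chiral dioxirane, spiro transition state) of the only unhindered trisubstituted E‑olefin; the ent‑ketone gives the S,S epoxide, and the neopentyl tetrasubstituted Δ2 olefin is too hindered for this bulky dioxirane.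

**Step 12**
Reactants: 14
Product: 15 bromophycolide A O‑pivalate (6S,7S,10R,11S,14S)
Conditions: Li2NiBr4, THF, 0 → 23 °C
Reagents that add atoms: dilithium tetrabromonickelate, [Li+].[Li+].[Br-].[Br-].Br[Ni]Br (adds Br; H from work‑up)
Why: SN2 opening of the trisubstituted epoxide by soft bromide at the less substituted C10 inverts C10 (S → R) and leaves the C11–O bond intact (11S tertiary alcohol), giving the anti bromohydrin.

**Step 13**
Reactants: 15
Product: 16 bromophycolide A
Conditions: N2H4·HOAc, DMF (or THF/MeOH), 0 → 23 °C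
Reagents that add atoms: none
Why: Near‑neutral hydrazinolysis cleaves the activated aryl pivalate, while the hindered alkyl benzoate lactone is inert and no alkoxide is formed that could close the bromohydrin to an epoxide.

## Compound list

1 | allyl 4‑hydroxybenzoate | C=CCOC(=O)c1ccc(O)cc1 | starting material
2 | (2E,6E)‑farnesyl bromide | CC(C)=CCC/C(C)=C/CC/C(C)=C/CBr | starting material
3 | allyl 3‑farnesyl‑4‑hydroxybenzoate | C=CCOC(=O)c1ccc(O)c(C/C=C(C)/CC/C=C(C)/CCC=C(C)C)c1 | intermediate
4 | allyl 3‑farnesyl‑4‑(pivaloyloxy)benzoate | C=CCOC(=O)c1ccc(OC(=O)C(C)(C)C)c(C/C=C(C)/CC/C=C(C)/CCC=C(C)C)c1 | intermediate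
5 | (10E)‑12‑hydroxy derivative of 4 | C=CCOC(=O)c1ccc(OC(=O)C(C)(C)C)c(C/C=C(C)/CC/C=C(C)/CC/C=C(C)/CO)c1 | intermediate
6 | (10E)‑12‑bromo derivative of 4 | C=CCOC(=O)c1ccc(OC(=O)C(C)(C)C)c(C/C=C(C)/CC/C=C(C)/CC/C=C(C)/CBr)c1 | intermediate
7 | (6S,7S)‑bromocyclohexene with 12‑bromo side chain | CC1=C(Cc2cc(ccc2OC(=O)C(C)(C)C)C(=O)OCC=C)[C@](C)(CC/C=C(C)/CBr)[C@@H](Br)CC1 | intermediate
8 | 3‑methyl‑3‑(trimethylsilyloxy)butan‑2‑one | CC(=O)C(C)(C)O[Si](C)(C)C | starting material
9 | C14 ketone, C15‑OTMS | CC1=C(Cc2cc(ccc2OC(=O)C(C)(C)C)C(=O)OCC=C)[C@](C)(CC/C=C(C)/CCC(=O)C(C)(C)O[Si](C)(C)C)[C@@H](Br)CC1 | intermediate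
10 | (14S)‑14,15‑diol allyl ester | CC1=C(Cc2cc(ccc2OC(=O)C(C)(C)C)C(=O)OCC=C)[C@](C)(CC/C=C(C)/CC[C@H](O)C(C)(C)O)[C@@H](Br)CC1 | intermediate
11 | (14S)‑14,15‑diol seco acid | CC1=C(Cc2cc(ccc2OC(=O)C(C)(C)C)C(=O)O)[C@](C)(CC/C=C(C)/CC[C@H](O)C(C)(C)O)[C@@H](Br)CC1 | intermediate
12 | macrolactone, 15‑OH, Δ10 | CC1=C2Cc3cc(ccc3OC(=O)C(C)(C)C)C(=O)O[C@H](C(C)(C)O)CC/C(C)=C/CC[C@]2(C)[C@@H](Br)CC1 | intermediate
13 | macrolactone, 15‑Br, Δ10 | CC1=C2Cc3cc(ccc3OC(=O)C(C)(C)C)C(=O)O[C@H](C(C)(C)Br)CC/C(C)=C/CC[C@]2(C)[C@@H](Br)CC1 | intermediate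
14 | (10S,11S)‑epoxide | CC1=C2Cc3cc(ccc3OC(=O)C(C)(C)C)C(=O)O[C@H](C(C)(C)Br)CC[C@]4(C)O[C@H]4CC[C@]2(C)[C@@H](Br)CC1 | intermediate
15 | bromophycolide A O‑pivalate | CC1=C2Cc3cc(ccc3OC(=O)C(C)(C)C)C(=O)O[C@H](C(C)(C)Br)CC[C@](C)(O)[C@H](Br)CC[C@]2(C)[C@@H](Br)CC1 | intermediate
16 | bromophycolide A | CC1=C2Cc3cc(ccc3O)C(=O)O[C@H](C(C)(C)Br)CC[C@](C)(O)[C@H](Br)CC[C@]2(C)[C@@H](Br)CC1 | target

## Summary

Total steps: 13. Longest linear sequence: 13 (from 1; compounds 2 and 8 are purchased).

Three steps most likely to fail: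

1. **Step 5 (enantioselective bromocyclization).** Asymmetric induction is untested for an alkene‑terminated monocyclization, Br+ can also engage Δ2, and the olefin isomers must be equilibrated to Δ2. Fallback: run the cyclization racemically (BDSB, MeNO2, −25 °C) and resolve through the reagent‑controlled C14 centre, since after steps 6–9 the two ring enantiomers are diastereomeric macrolactones 12 that can be separated by chromatography.
2. **Step 10 (tertiary C15‑OH → Br).** Risks are elimination to the isopropenyl compound, bromide attack at C14 (giving the 16‑membered isomer) and participation by Δ10. Fallback: make the C–Br bond α to a carbonyl instead. Alkylate 7 with the kinetic enolate of 3‑methylbutan‑2‑one, brominate the tertiary α‑carbon via the thermodynamic silyl enol ether and NBS, CBS‑reduce the α‑bromoketone to the (14S)‑bromohydrin, and lactonize that.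
3. **Step 11 (Shi epoxidation in the macrocycle, then step 12).** The macrocycle's own facial bias or oxidation of Δ2 could override catalyst control, and the tertiary bromide is exposed to pH 10.5. Fallback: epoxidize and open Δ10 on acyclic ketone 9, where selectivity is purely catalyst‑controlled, and mask the C11‑OH as a TES ether. Then carry out CBS reduction, lactonization and C15 bromination, and remove TES with HF·pyridine at the end.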